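**Retrosynthetic overview**

1. The target gambiriin comes from global hydrogenolysis (ten benzyl ethers, two aryl bromides) of its protected form. The 3-OH of the catechin unit comes from hydroboration–oxidation of a flav-3-ene anti to the 2-aryl group, and the flav-3-ene from decarbonylation of a 2H-chromene-3-carbaldehyde.
2. Key disconnection: ring C of the catechin unit is the only ring that is built, and it is built last. A ring-A salicylaldehyde that already carries the whole chalcan unit at C6 is joined to 3,4-bis(benzyloxy)cinnamaldehyde by an amine-catalysed oxa-Michael/aldol condensation (O1–C2 first, then ring closure through C3–C4). The formyl group on C3 is a traceless activator.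
3. Enabling feature: on ring A the free hydroxyl O1 (on C8a) and the formyl carbon C4 (on C4a) are ortho to each other, while O5 and O7 are benzylated. O1 can therefore start the sequence, C3 can only close onto C4, and the pyran ring can only be fused on the O1 side, which fixes the 6-linkage.
4. Methine–C6 bond: silyl-triflate opening of the O1–C2 bond of perbenzylated 6,8-dibromo-(+)-catechin and capture of the benzylic cation, with inversion, by a 3,5-bis(benzyloxy)phenyl silyl ether. Desilylation and ortho-formylation then give the salicylaldehyde.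
5. Order of rings: all five benzene rings are bought ((+)-catechin, 3,5-bis(benzyloxy)phenol, 3,4-bis(benzyloxy)benzaldehyde). The pyran ring of the catechin donor is opened in step 5, and ring C of the lower unit is closed in step 10.

Key step: step 10

Remark: the sense of induction of the prolinol catalyst in step 10 is taken from the usual face-shielding model of its E-iminium ion (the nucleophile adds opposite to the diphenyl(silyloxy)methyl group). If the opposite sense were found, the enantiomeric catalyst would be used.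

**Route**

Step 1
Reactants: 1 (+)-catechin
Product: 2 (2R,3S)-5,7-bis(benzyloxy)-2-[3,4-bis(benzyloxy)phenyl]chroman-3-ol
Conditions: BnBr (4.4 equiv), K2CO3, DMF, 0 °C → rt
Reagents that add atoms: benzyl bromide BrCc1ccccc1
Why: Williamson etherification in which the carbonate deprotonates only the four phenols, so the secondary alcohol stays free and the mild base leaves C2 and C3 untouched.

Step 2
Reactants: 2 tetra-O-benzylcatechin
Product: 3 (2R,3S)-3,5,7-tris(benzyloxy)-2-[3,4-bis(benzyloxy)phenyl]chromane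
Conditions: NaH, BnBr, Bu4NI (cat.), DMF, 0 °C → rt
Reagents that add atoms: benzyl bromide BrCc1ccccc1
Why: Williamson etherification of the secondary alkoxide, which removes the only free hydroxyl before the cationic chemistry of step 5 without touching a stereocentre.

Step 3
Reactants: 3 penta-O-benzylcatechin
Product: 4 (2R,3S)-3,5,7-tris(benzyloxy)-2-[3,4-bis(benzyloxy)phenyl]-6,8-dibromochromane
Conditions: NBS (2.1 equiv), CH2Cl2, −10 °C → rt, dark
Reagents that add atoms: N-bromosuccinimide O=C1CCC(=O)N1Br
Why: electrophilic aromatic bromination that should take place only at C6 and C8 of the trioxygenated ring A, which is far more activated than the catechol ring, and that blocks both nucleophilic carbons of this ring for step 5.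

Step 4
Reactants: 5 3,5-bis(benzyloxy)phenol
Product: 6 [3,5-bis(benzyloxy)phenoxy]triisopropylsilane
Conditions: iPr3SiCl, imidazole, DMF, rt
Reagents that add atoms: triisopropylsilyl chloride CC(C)[Si](Cl)(C(C)C)C(C)C
Why: silylation of the phenol marks the future O1 with a bulky group that is orthogonal to benzyl ethers and shields its two neighbouring ring carbons.

Step 5
Reactants: 4 dibromo-penta-O-benzylcatechin; 6 aryl silyl ether
Product: 8 (1R,2S)-2-benzyloxy-1-[3,4-bis(benzyloxy)phenyl]-1-[2,6-bis(benzyloxy)-4-(triisopropylsilyloxy)phenyl]-3-[2,4-bis(benzyloxy)-3,5-dibromo-6-hydroxyphenyl]propane, via aryl trimethylsilyl ether 7 (not isolated)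
Conditions: TMSOTf (1.2 equiv), 2,6-di-tert-butyl-4-methylpyridine (1.5 equiv), CH2Cl2, −78 → −30 °C (arene in threefold excess); then 0.5 M aq HCl/THF, 0 °C
Reagents that add atoms: trimethylsilyl trifluoromethanesulfonate C[Si](C)(C)OS(=O)(=O)C(F)(F)F
Why: Friedel–Crafts alkylation by benzylic ether ionisation, in which silylation of O1 lets the O1–C2 bond of 4 ionise to a 4-alkoxybenzyl cation while the aryloxide leaves as its trimethylsilyl ether 7 and cannot re-close, the dibrominated ring cannot attack the cation, and arene 6 should capture it through the carbon between its two benzyloxy groups (the two CH next to the bulky silyl ether are shielded) on the face opposite to the departing aryloxide and the CH2Ar branch, so that the former C2 is inverted to the (1R) methine centre while the carbinol centre is untouched; the hindered pyridine takes up the triflic acid so that the benzyl and triisopropylsilyl ethers survive, and dilute acid then hydrolyses only the labile aryl trimethylsilyl ether.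

Step 6
Reactants: 8 ring-opened phenol
Product: 9 (1R,2S)-2-benzyloxy-1-[3,4-bis(benzyloxy)phenyl]-1-[2,6-bis(benzyloxy)-4-(triisopropylsilyloxy)phenyl]-3-[2,4,6-tris(benzyloxy)-3,5-dibromophenyl]propane
Conditions: NaH (1.2 equiv), BnBr (1.3 equiv), THF/DMF, 0 °C
Reagents that add atoms: benzyl bromide BrCc1ccccc1
Why: Williamson etherification of the only free (hindered, acidic) phenol under conditions that the aryl triisopropylsilyl ether tolerates, so that O1 stays the single differentiated oxygen.

Step 7
Reactants: 9 silyl ether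
Product: 10 (1R,2S)-2-benzyloxy-1-[3,4-bis(benzyloxy)phenyl]-1-[2,6-bis(benzyloxy)-4-hydroxyphenyl]-3-[2,4,6-tris(benzyloxy)-3,5-dibromophenyl]propane
Conditions: TBAF (1.1 equiv), AcOH (1.1 equiv), THF, 0 °C
Reagents that add atoms: none
Why: fluoride-induced desilylation frees O1 alone, since all other oxygens are benzyl ethers that fluoride does not cleave.

Step 8
Reactants: 10 phenol
Product: 11 2,4-bis(benzyloxy)-6-hydroxy-3-{(1R,2S)-2-benzyloxy-1-[3,4-bis(benzyloxy)phenyl]-3-[2,4,6-tris(benzyloxy)-3,5-dibromophenyl]propyl}benzaldehyde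
Conditions: MgCl2, Et3N, (CH2O)n, MeCN, 70 °C; aq HCl
Reagents that add atoms: paraformaldehyde (formaldehyde) C=O
Why: magnesium-phenoxide-directed ortho-formylation (Casnati–Skattebøl) delivers formaldehyde only to a carbon next to the free O1, the two such carbons being constitutionally equivalent, and stops after one formyl group because the chelated salicylaldehyde is deactivated.

Step 9
Reactants: 12 3,4-bis(benzyloxy)benzaldehyde
Product: 13 (E)-3-[3,4-bis(benzyloxy)phenyl]prop-2-enal
Conditions: Ph3P=CHCHO (1.05 equiv), PhMe, 80 °C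
Reagents that add atoms: (triphenylphosphoranylidene)acetaldehyde O=CC=P(c1ccccc1)(c1ccccc1)c1ccccc1
Why: Wittig olefination with a stabilised ylide gives the E-enal in one step.

Step 10
Reactants: 11 salicylaldehyde; 13 cinnamaldehyde
Product: 14 (2R)-5,7-bis(benzyloxy)-2-[3,4-bis(benzyloxy)phenyl]-6-{(1R,2S)-2-benzyloxy-1-[3,4-bis(benzyloxy)phenyl]-3-[2,4,6-tris(benzyloxy)-3,5-dibromophenyl]propyl}-2H-chromene-3-carbaldehyde
Conditions: (S)-2-[diphenyl(trimethylsilyloxy)methyl]pyrrolidine (20 mol%), 2-nitrobenzoic acid (20 mol%), 4 Å MS, PhMe, rt → 40 °C, dark (enal in twofold excess)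
Reagents that add atoms: none
Why: The secondary amine condenses with enal 13 to an E-iminium ion, O1 of 11 adds to its β-carbon (oxa-Michael, O1–C2), and the enamine so formed attacks the ortho formyl carbon C4 through C3 in an intramolecular aldol reaction that closes ring C, after which loss of water and hydrolysis give enal 14 and return the catalyst. The closest known reaction type is the diarylprolinol silyl ether catalysed domino oxa-Michael/aldol condensation of salicylaldehydes with cinnamaldehydes to 2-aryl-2H-chromene-3-carbaldehydes. Ring C (O1, C2, C3, C4, C4a, C8a) is closed at the C3–C4 bond in a 6-(enolexo)-exo-trig aldol mode, the attacked C=O and the enamine double bond both lying outside the new ring. The only new stereocentre, C2, is set by the catalyst, whose diphenyl(silyloxy)methyl group shields one face of the iminium ion so that O1 should add to the open face and give the (2R) centre, and because the oxa-Michael step is reversible the irreversible aldol/dehydration drains the favoured adduct, while the distant centres of the chalcan unit should not interfere. The step needs chemo- and regioselectivity, and both are secured by the substrate: O1 is the only free hydroxyl of 11 and the only oxygen next to the formyl group, so the pyran ring can only be fused on the O1 side of ring A, which gives the 6-linked skeleton. The formyl group on C3 that makes C3 nucleophilic is removed in step 11.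

Step 11
Reactants: 14 chromene-3-carbaldehyde
Product: 15 5,7-bis(benzyloxy)-2-[3,4-bis(benzyloxy)phenyl]-6-{(1R,2S)-2-benzyloxy-1-[3,4-bis(benzyloxy)phenyl]-3-[2,4,6-tris(benzyloxy)-3,5-dibromophenyl]propyl}-2H-chromene (flav-3-ene; C2 arrangement as in 14, (2S) by the sequence rule)
Conditions: RhCl(PPh3)3 (1.2 equiv), PhMe, 90 °C, dark
Reagents that add atoms: none
Why: Tsuji–Wilkinson decarbonylation, in which oxidative addition of the formyl C–H bond to monovalent rhodium, CO de-insertion and C–H reductive elimination replace the C3 formyl group by hydrogen with the C3=C4 double bond kept in place and C2 not involved.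

Step 12
Reactants: 15 flav-3-ene
Product: 17 (2R,3S)-5,7-bis(benzyloxy)-2-[3,4-bis(benzyloxy)phenyl]-6-{(1R,2S)-2-benzyloxy-1-[3,4-bis(benzyloxy)phenyl]-3-[2,4,6-tris(benzyloxy)-3,5-dibromophenyl]propyl}chroman-3-ol, via C3 alkylborane 16 (not isolated)
Conditions: BH3·SMe2 (3 equiv), THF, 0 °C → rt; then NaOH, H2O2, 0 °C → rt
Reagents that add atoms: borane–dimethyl sulfide [BH3-][S+](C)C; hydrogen peroxide OO
Why: hydroboration–oxidation, in which boron should add to C3 (the alkene carbon remote from the electron-rich ring A and its 5-benzyloxy group) from the face opposite to the 2-aryl group and the C–B bond is oxidised with retention, which sets (3S) trans to the 2-aryl group as in 2,3-trans-flavan-3-ols made from flav-3-enes.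

Step 13
Reactants: 17 protected target
Product: 18 (2R,3S)-2-(3,4-dihydroxyphenyl)-6-[(1R,2S)-1-(3,4-dihydroxyphenyl)-2-hydroxy-3-(2,4,6-trihydroxyphenyl)propyl]chromane-3,5,7-triol (the target gambiriin)
Conditions: H2 (1 atm), Pd(OH)2/C, Et3N (2.5 equiv), THF/MeOH/H2O, rt
Reagents that add atoms: none
Why: catalytic hydrogenolysis cleaves the ten benzyl ethers and both aryl C–Br bonds in one operation (the amine takes up HBr), while the four stereocentres, the O1–C2 bond and the diaryl methine are not affected under these mild conditions.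

**Compound list**

1 | (+)-catechin, (2R,3S) | O[C@H]1Cc2c(O)cc(O)cc2O[C@@H]1c1ccc(O)c(O)c1 | starting material
2 | 5,7,3',4'-tetra-O-benzyl-(+)-catechin, (2R,3S) | O[C@H]1Cc2c(OCc3ccccc3)cc(OCc3ccccc3)cc2O[C@@H]1c1ccc(OCc2ccccc2)c(OCc2ccccc2)c1 | intermediate
3 | 3,5,7,3',4'-penta-O-benzyl-(+)-catechin, (2R,3S) | C(c1ccccc1)O[C@H]1Cc2c(OCc3ccccc3)cc(OCc3ccccc3)cc2O[C@@H]1c1ccc(OCc2ccccc2)c(OCc2ccccc2)c1 | intermediate
4 | 6,8-dibromo-3,5,7,3',4'-penta-O-benzyl-(+)-catechin, (2R,3S) | C(c1ccccc1)O[C@H]1Cc2c(OCc3ccccc3)c(Br)c(OCc3ccccc3)c(Br)c2O[C@@H]1c1ccc(OCc2ccccc2)c(OCc2ccccc2)c1 | intermediate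
5 | 3,5-bis(benzyloxy)phenol | Oc1cc(OCc2ccccc2)cc(OCc2ccccc2)c1 | starting material
6 | [3,5-bis(benzyloxy)phenoxy]triisopropylsilane | CC(C)[Si](Oc1cc(OCc2ccccc2)cc(OCc2ccccc2)c1)(C(C)C)C(C)C | intermediate
7 | ring-opened adduct as aryl trimethylsilyl ether on the dibrominated ring, (1R,2S), O1 as triisopropylsilyl ether | C[Si](C)(C)Oc1c(Br)c(OCc2ccccc2)c(Br)c(OCc2ccccc2)c1C[C@H](OCc1ccccc1)[C@H](c1ccc(OCc2ccccc2)c(OCc2ccccc2)c1)c1c(OCc2ccccc2)cc(O[Si](C(C)C)(C(C)C)C(C)C)cc1OCc1ccccc1 | intermediate
8 | ring-opened adduct, (1R,2S), free phenol on the dibrominated ring, O1 as silyl ether | Oc1c(Br)c(OCc2ccccc2)c(Br)c(OCc2ccccc2)c1C[C@H](OCc1ccccc1)[C@H](c1ccc(OCc2ccccc2)c(OCc2ccccc2)c1)c1c(OCc2ccccc2)cc(O[Si](C(C)C)(C(C)C)C(C)C)cc1OCc1ccccc1 | intermediate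
9 | O-benzyl ether of 8, (1R,2S) | C(c1ccccc1)Oc1c(Br)c(OCc2ccccc2)c(Br)c(OCc2ccccc2)c1C[C@H](OCc1ccccc1)[C@H](c1ccc(OCc2ccccc2)c(OCc2ccccc2)c1)c1c(OCc2ccccc2)cc(O[Si](C(C)C)(C(C)C)C(C)C)cc1OCc1ccccc1 | intermediate
10 | ring-A phenol (free O1), (1R,2S) | C(c1ccccc1)Oc1c(Br)c(OCc2ccccc2)c(Br)c(OCc2ccccc2)c1C[C@H](OCc1ccccc1)[C@H](c1ccc(OCc2ccccc2)c(OCc2ccccc2)c1)c1c(OCc2ccccc2)cc(O)cc1OCc1ccccc1 | intermediate
11 | ring-A salicylaldehyde, (1R,2S) | C(c1ccccc1)Oc1c(Br)c(OCc2ccccc2)c(Br)c(OCc2ccccc2)c1C[C@H](OCc1ccccc1)[C@H](c1ccc(OCc2ccccc2)c(OCc2ccccc2)c1)c1c(OCc2ccccc2)c(C=O)c(O)cc1OCc1ccccc1 | intermediate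
12 | 3,4-bis(benzyloxy)benzaldehyde | O=Cc1ccc(OCc2ccccc2)c(OCc2ccccc2)c1 | starting material
13 | (E)-3-[3,4-bis(benzyloxy)phenyl]prop-2-enal | O=C/C=C/c1ccc(OCc2ccccc2)c(OCc2ccccc2)c1 | intermediate
14 | (2R)-2-aryl-2H-chromene-3-carbaldehyde carrying the (1R,2S) chalcan unit at C6 | C(c1ccccc1)Oc1c(Br)c(OCc2ccccc2)c(Br)c(OCc2ccccc2)c1C[C@H](OCc1ccccc1)[C@H](c1ccc(OCc2ccccc2)c(OCc2ccccc2)c1)c1c(OCc2ccccc2)cc2c(c1OCc1ccccc1)C=C(C=O)[C@@H](c1ccc(OCc3ccccc3)c(OCc3ccccc3)c1)O2 | intermediate
15 | flav-3-ene (C2 arrangement as in 14) carrying the (1R,2S) chalcan unit at C6 | C(c1ccccc1)Oc1c(Br)c(OCc2ccccc2)c(Br)c(OCc2ccccc2)c1C[C@H](OCc1ccccc1)[C@H](c1ccc(OCc2ccccc2)c(OCc2ccccc2)c1)c1c(OCc2ccccc2)cc2c(c1OCc1ccccc1)C=C[C@@H](c1ccc(OCc3ccccc3)c(OCc3ccccc3)c1)O2 | intermediate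
16 | 2,3-trans C3 alkylborane (shown as RBH2) | C(c1ccccc1)Oc1c(Br)c(OCc2ccccc2)c(Br)c(OCc2ccccc2)c1C[C@H](OCc1ccccc1)[C@H](c1ccc(OCc2ccccc2)c(OCc2ccccc2)c1)c1c(OCc2ccccc2)cc2c(c1OCc1ccccc1)C[C@H](B)[C@@H](c1ccc(OCc3ccccc3)c(OCc3ccccc3)c1)O2 | intermediate
17 | deca-O-benzyl-dibromo derivative of the target, (2R,3S) flavan-3-ol with (1R,2S) chalcan unit | C(c1ccccc1)Oc1c(Br)c(OCc2ccccc2)c(Br)c(OCc2ccccc2)c1C[C@H](OCc1ccccc1)[C@H](c1ccc(OCc2ccccc2)c(OCc2ccccc2)c1)c1c(OCc2ccccc2)cc2c(c1OCc1ccccc1)C[C@H](O)[C@@H](c1ccc(OCc3ccccc3)c(OCc3ccccc3)c1)O2 | intermediate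
18 | the target gambiriin, (2R,3S) flavan-3-ol linked at C6 to the (1R,2S) chalcan unit | Oc1cc(O)c(C[C@H](O)[C@H](c2ccc(O)c(O)c2)c2c(O)cc3c(c2O)C[C@H](O)[C@@H](c2ccc(O)c(O)c2)O3)c(O)c1 | target

**Step count and risks**

Total step count: 13. Longest linear sequence: 11 steps (steps 1, 2, 3, 5, 6, 7, 8, 10, 11, 12, 13).

Steps most likely to fail:

Step 5. The arene may be alkylated at a carbon next to the silyl ether instead of the carbon between the two benzyloxy groups. Capture of the congested cation may also be slow, so that the cation loses a proton or lives long enough for facial selectivity to erode. The fallback sets out from 4 and replaces arene 6 by free phloroglucinol, which is symmetrical, more nucleophilic and less hindered. Compound 4 and phloroglucinol (5 equiv) with BF3·OEt2 in 1,4-dioxane/CH2Cl2 at 0 °C should give the ring-opened tetraphenol F1 by the same anti capture. Silylation with iPr3SiCl (1.0 equiv) and imidazole in DMF at −20 °C should take the least hindered hydroxyl, the one para to the new C–C bond, and give the mono-silyl ether F2. Benzylation of the three remaining phenols (BnBr, K2CO3, Bu4NI, acetone, 50 °C) then gives 9, where the route is rejoined before step 7.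

Step 10. The intramolecular aldol onto the electron-rich formyl group, which is flanked by two ortho substituents, may be slow. The reversible oxa-Michael adduct would then not drain, enal 13 would be lost to self-condensation, and catalyst control at C2 could be incomplete. The fallback sets out from 11 and 13 and closes ring C by olefin metathesis, still through the C3–C4 bond. Methylenation of 11 (Ph3PCH3Br, KOtBu, THF, excess ylide) gives the vinylphenol F3. Reduction of 13 (NaBH4, MeOH, 0 °C) gives the cinnamyl alcohol F4, and ClCO2Me/pyridine converts it into the methyl carbonate F5. Asymmetric allylic etherification of the phenoxide of F3 with F5 ([Ir(cod)Cl]2, binaphthol-derived phosphoramidite ligand with a bis(1-phenylethyl)amino group, enantiomer chosen for the required C2 arrangement, THF, rt) should give the branched aryl allyl ether F6. Ring-closing metathesis with the second-generation Grubbs catalyst (CH2Cl2, 40 °C) gives 15, where the route is rejoined before step 12; step 11 is then not needed.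

Step 11. At the temperature needed for CO extrusion from the conjugated acyl rhodium hydride, the 2H-chromene may open and re-close electrocyclically, with loss of configuration at C2. The double bond may also move to the 4H-chromene, or the extrusion may stall. The fallback sets out from 14 and turns the formyl carbon into the leaving part of an ester instead. Conjugate reduction with [CuH(PPh3)]6 (benzene, rt, then DBU to equilibrate C3) should give the 2,3-trans saturated aldehyde F7. Baeyer–Villiger oxidation (mCPBA, NaHCO3, CH2Cl2, 0 °C) with migration of the secondary carbon and retention gives the formate F8. Methanolysis (K2CO3, MeOH/THF) gives 17, where the route is rejoined before step 13; step 12 is then not needed.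

**Further compounds**

F1 | step 5 | ring-opened adduct with free phloroglucinol ring, (1R,2S) | Oc1c(Br)c(OCc2ccccc2)c(Br)c(OCc2ccccc2)c1C[C@H](OCc1ccccc1)[C@H](c1ccc(OCc2ccccc2)c(OCc2ccccc2)c1)c1c(O)cc(O)cc1O
F2 | step 5 | mono-triisopropylsilyl ether of F1 at the hydroxyl para to the methine, (1R,2S) | Oc1c(Br)c(OCc2ccccc2)c(Br)c(OCc2ccccc2)c1C[C@H](OCc1ccccc1)[C@H](c1ccc(OCc2ccccc2)c(OCc2ccccc2)c1)c1c(O)cc(O[Si](C(C)C)(C(C)C)C(C)C)cc1O
F3 | step 10 | ring-A 2-vinylphenol from 11, (1R,2S) | C(c1ccccc1)Oc1c(Br)c(OCc2ccccc2)c(Br)c(OCc2ccccc2)c1C[C@H](OCc1ccccc1)[C@H](c1ccc(OCc2ccccc2)c(OCc2ccccc2)c1)c1c(OCc2ccccc2)c(C=C)c(O)cc1OCc1ccccc1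
F4 | step 10 | (E)-3-[3,4-bis(benzyloxy)phenyl]prop-2-en-1-ol | OC/C=C/c1ccc(OCc2ccccc2)c(OCc2ccccc2)c1
F5 | step 10 | (E)-3-[3,4-bis(benzyloxy)phenyl]allyl methyl carbonate | COC(=O)OC/C=C/c1ccc(OCc2ccccc2)c(OCc2ccccc2)c1
F6 | step 10 | branched aryl 1-arylallyl ether of F3 (C2 arrangement as in 15) | C(c1ccccc1)Oc1c(Br)c(OCc2ccccc2)c(Br)c(OCc2ccccc2)c1C[C@H](OCc1ccccc1)[C@H](c1ccc(OCc2ccccc2)c(OCc2ccccc2)c1)c1c(OCc2ccccc2)c(C=C)c(O[C@@H](C=C)c2ccc(OCc3ccccc3)c(OCc3ccccc3)c2)cc1OCc1ccccc1
F7 | step 11 | 2,3-trans-flavan-3-carbaldehyde from 14 | C(c1ccccc1)Oc1c(Br)c(OCc2ccccc2)c(Br)c(OCc2ccccc2)c1C[C@H](OCc1ccccc1)[C@H](c1ccc(OCc2ccccc2)c(OCc2ccccc2)c1)c1c(OCc2ccccc2)cc2c(c1OCc1ccccc1)C[C@H](C=O)[C@@H](c1ccc(OCc3ccccc3)c(OCc3ccccc3)c1)O2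
F8 | step 11 | 3-O-formate of 17, (2R,3S) | C(c1ccccc1)Oc1c(Br)c(OCc2ccccc2)c(Br)c(OCc2ccccc2)c1C[C@H](OCc1ccccc1)[C@H](c1ccc(OCc2ccccc2)c(OCc2ccccc2)c1)c1c(OCc2ccccc2)cc2c(c1OCc1ccccc1)C[C@H](OC=O)[C@@H](c1ccc(OCc3ccccc3)c(OCc3ccccc3)c1)O2
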